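The route rests on disconnecting the quaternary C5 of the cyclohexane ring (C1 carries the exocyclic enal, C4 the tertiary hydroxyl, C5 the methyl and the homofarnesyl chain, C6 the hydroxypropyl arm) back to a carvone-derived ketone whose carbonyl carbon becomes C5. The key step exploits the C4 hydroxyl next to C5: as its zinc alkoxide it steers methylene onto the adjacent exocyclic methoxymethylene group and closes a spiro-cyclopropane that fixes C5 in one operation (CH2, the later methyl, cis to OH; the masked aldehyde carbon trans). The precursor is the tertiary allylic alcohol carrying the enol ether at C5, allyl at C6 and isopropenyl at C1.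

Key step: step 7

Remark: the ring numbering of the target (C1 to C6 as above) is used for all ring intermediates.
Assumption: the Wittig reaction of step 6 is taken to give mainly the E enol ether; any Z isomer would give the epimer at the methoxy-bearing cyclopropane carbon, which converges in step 14.
Assumption: the (S)-configured phosphoric acid of step 19 is taken to direct the allenylboronate to the Si face of 3-methylbut-2-enal, as it does with aryl aldehydes; were the sense opposite, its enantiomer would be used.

Step 1
Reactants: 1 (S)-(+)-carvone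
Product: 2 carvone 2,3-epoxide (oxygen trans to isopropenyl)
Conditions: H2O2 (30% aq.), NaOH (cat.), MeOH, 0 °C
Reagents that add atoms: hydrogen peroxide, OO
Why: Weitz–Scheffer nucleophilic epoxidation touches only the enone, and axial attack of hydroperoxide anti to the equatorial isopropenyl group sets the oxygen-bearing carbon (the later C4) with oxygen trans to isopropenyl.

Step 2
Reactants: 2 carvone 2,3-epoxide
Product: 3 p-menth-8-ene-1,2-diol (tertiary OH trans to isopropenyl; secondary carbinol as epimer mixture)
Conditions: LiAlH4, THF, 0 °C → reflux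
Reagents that add atoms: none
Why: Hydride reduction of the ketone and SN2 opening of the epoxide at its secondary carbon leave the tertiary C4–O bond untouched, and the new secondary carbinol centre is erased in step 3.

Step 3
Reactants: 3 p-menth-8-ene-1,2-diol
Product: 4 (2S,5S)-2-hydroxy-2-methyl-5-(prop-1-en-2-yl)cyclohexan-1-one
Conditions: IBX (2-iodoxybenzoic acid), DMSO, 25 °C
Reagents that add atoms: none
Why: IBX oxidation converts the secondary alcohol of a 1,2-diol into the α-hydroxy ketone without glycol cleavage and cannot oxidise the tertiary alcohol.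

Step 4
Reactants: 4 α-hydroxy ketone
Product: 5 triethylsilyl ether of 4
Conditions: Et3SiOTf, 2,6-lutidine, CH2Cl2, −78 → 0 °C
Reagents that add atoms: triethylsilyl trifluoromethanesulfonate, CC[Si](CC)(CC)OS(=O)(=O)C(F)(F)F
Why: O-silylation of the tertiary alcohol blocks alkoxide chemistry (O-allylation, α-ketol shift) during the enolate alkylation and the Wittig reaction.

Step 5
Reactants: 5 silyl ether; 6 allyl bromide
Product: 8 6-allyl ketone (allyl trans to isopropenyl), via lithium enolate 7 (not isolated)
Conditions: LiN(i-Pr)2, THF, −78 °C; then 6, DMPU, −78 → −20 °C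
Reagents that add atoms: none
Why: Kinetic enolate alkylation can occur only at C6 (the other α-carbon is quaternary), and the electrophile enters anti to the neighbouring isopropenyl group, so C6 is set with allyl trans to isopropenyl, which is also the diequatorial thermodynamic isomer.

Step 6
Reactants: 8 6-allyl ketone; 9 (methoxymethyl)triphenylphosphonium chloride
Product: 11 (1S,3R,4S)-3-allyl-2-[(E)-methoxymethylidene]-1-methyl-4-(prop-1-en-2-yl)cyclohexan-1-ol, via TES enol ether 10 (not isolated)
Conditions: 9, KOtBu, THF, 0 → 40 °C; then Bu4NF, 25 °C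
Reagents that add atoms: none
Why: Wittig methoxymethylenation with the small alkoxy ylide tolerates the hindered ketone and should place the methoxy group away from the fully substituted C4 (E), and fluoride then frees the tertiary alcohol in the same flask without touching a ring stereocentre.

Step 7
Reactants: 11 hydroxy enol ether
Product: 13 spiro methoxycyclopropane (cyclopropane CH2 cis to the C4 hydroxyl), via ethylzinc alkoxide 12 (not isolated)
Conditions: Et2Zn, CH2I2, CH2Cl2, −10 → 0 °C; pyridine, then aq. NaHCO3
Reagents that add atoms: diiodomethane, ICI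
Why: Et2Zn turns the C4 hydroxyl into an ethylzinc alkoxide that holds the (iodomethyl)zinc carbenoid, and methylene is passed to the neighbouring exocyclic enol ether through the butterfly transition state of the Simmons–Smith reaction (Furukawa variant), a concerted syn addition. The closest known reaction type is the hydroxyl-directed cyclopropanation of cyclic allylic alcohols and of enol ethers used for geminal alkylation. The three-membered ring, spiro at C5, is closed by simultaneous formation of the C5–CH2 and CH2–CH(OMe) bonds in a [2+1] addition. C5 is controlled by the C4 alkoxide, which delivers CH2 to the face it occupies while the C4 methyl shields the other face, so CH2 ends cis to the hydroxyl; the CH(OMe) centre follows stereospecifically from the E enol ether and is erased in step 14. The step needs face selectivity at C5 and site selectivity over the allyl and isopropenyl groups, and both come from intramolecular delivery to the only alkene that is allylic to the alkoxide and, as an enol ether, the most electron-rich. The work-up is kept basic because the β-methoxycyclopropyl carbinol is acid-labile.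

Step 8
Reactants: 13 spiro methoxycyclopropane
Product: 15 primary alcohol (C6 3-hydroxypropyl arm), via trialkylborane 14 (not isolated)
Conditions: bis(3-methylbutan-2-yl)borane (Sia2BH, from BH3·THF and 2-methylbut-2-ene), THF, 0 °C; then NaOH, H2O2, 0 → 25 °C
Reagents that add atoms: hydrogen peroxide, OO
Why: Anti-Markovnikov hydroboration–oxidation with the bulky dialkylborane selects the monosubstituted allyl alkene over the 1,1-disubstituted, α-branched isopropenyl group and creates no stereocentre.

Step 9
Reactants: 15 diol
Product: 16 bis(tert-butyldimethylsilyl) ether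
Conditions: KN(SiMe3)2, THF, −78 °C; then t-BuMe2SiOTf, −78 → 0 °C
Reagents that add atoms: tert-butyldimethylsilyl trifluoromethanesulfonate, CC(C)(C)[Si](C)(C)OS(=O)(=O)C(F)(F)F
Why: Silylation through the potassium alkoxides avoids any oxonium intermediate at the cyclopropylcarbinyl C4 oxygen, and the robust tertiary silyl ether is needed because a free β-methoxycyclopropyl carbinol would ionise and unravel under the acid of step 14.

Step 10
Reactants: 16 bis-silyl ether
Product: 18 C1 methyl ketone, via ozonide 17 (not isolated)
Conditions: O3, CH2Cl2, −78 °C; then PPh3, −78 → 25 °C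
Reagents that add atoms: ozone, [O-][O+]=O
Why: Ozonolysis with reductive work-up cleaves the isopropenyl group, now the only C=C bond, while cyclopropane and silyl ethers are inert to ozone at −78 °C.

Step 11
Reactants: 18 methyl ketone
Product: 19 (Z)-trimethylsilyl enol ether (C1=C, silyloxy cis to C6)
Conditions: i-Pr2NMgBr, Me3SiCl, Et3N, HMPA, Et2O, 25 °C
Reagents that add atoms: chlorotrimethylsilane, C[Si](C)(C)Cl
Why: Thermodynamic enolisation with the bromomagnesium amide and in situ silylation gives the more substituted silyl enol ether, in which A(1,3) strain should place the slim oxygen, not the methyl, next to the branched C6 and so set the Z geometry.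

Step 12
Reactants: 19 silyl enol ether
Product: 21 (Z)-enol triflate, via lithium enolate 20 (not isolated)
Conditions: MeLi, THF, 0 °C; then PhNTf2, −78 → 0 °C
Reagents that add atoms: N-phenylbis(trifluoromethanesulfonimide), FC(F)(F)S(=O)(=O)N(c1ccccc1)S(=O)(=O)C(F)(F)F
Why: Methyllithium cleaves the Si–O bond to the regio- and stereodefined lithium enolate, which is O-sulfonylated by the triflimide with retention of double-bond geometry (enol triflate synthesis).

Step 13
Reactants: 21 enol triflate
Product: 22 methyl (Z)-enoate
Conditions: Pd(OAc)2 (cat.), 1,1′-bis(diphenylphosphino)ferrocene, CO (1 atm), MeOH, Et3N, DMF, 60 °C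
Reagents that add atoms: carbon monoxide, [C-]#[O+]; methanol, CO
Why: Palladium-catalysed methoxycarbonylation (oxidative addition of the triflate to zerovalent palladium, CO insertion, methanolysis) proceeds with retention of alkene geometry and leaves ethers and cyclopropane untouched.

Step 14
Reactants: 22 methyl enoate
Product: 23 C5 aldehyde (C5 methyl cis to the C4 silyloxy group; primary alcohol free)
Conditions: HCl (2 M aq.), THF, 45 °C
Reagents that add atoms: water, O
Why: Acid-promoted ring opening of the alkoxycyclopropane (geminal alkylation) protonates the unsubstituted CH2, cleaves the CH2–CH(OMe) bond and hydrolyses the oxocarbenium ion to the aldehyde, so C5 keeps its configuration with CH3 cis to the C4 oxygen, while the primary silyl ether is hydrolysed and the hindered tertiary one should survive.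

Step 15
Reactants: 23 aldehyde
Product: 24 C5 vinyl compound
Conditions: Ph3PCH3Br, KOtBu (less than one equivalent per phosphonium), THF, 0 → 25 °C
Reagents that add atoms: methyltriphenylphosphonium bromide, C[P+](c1ccccc1)(c1ccccc1)c1ccccc1.[Br-]
Why: Wittig methylenation of the non-enolisable neopentyl aldehyde touches no stereocentre, and the absence of excess base avoids γ-deprotonation of the enoate.

Step 16
Reactants: 24 vinyl ester
Product: 25 (Z)-allylic alcohol
Conditions: i-Bu2AlH, CH2Cl2, −78 → 0 °C; aq. potassium sodium tartrate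
Reagents that add atoms: none
Why: Aluminium hydride 1,2-reduction converts the conjugated ester into the allylic alcohol without change of alkene geometry and leaves the isolated vinyl group alone.

Step 17
Reactants: 25 allylic alcohol
Product: 26 triol (C4 hydroxyl free)
Conditions: Bu4NF, THF, 60 °C
Reagents that add atoms: none
Why: Fluoride cleavage of the hindered tertiary silyl ether is done here, on a robust intermediate, so that no forcing deprotection is needed once the epoxide is present.

Step 18
Reactants: 26 triol
Product: 27 bis-silyl ether (primary and allylic oxygens protected; C4 hydroxyl free)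
Conditions: t-BuMe2SiCl, imidazole, DMF, 0 → 25 °C
Reagents that add atoms: tert-butyldimethylsilyl chloride, CC(C)(C)[Si](C)(C)Cl
Why: Silyl chloride with imidazole silylates the two primary hydroxyls selectively and leaves the hindered tertiary alcohol free.

Step 19
Reactants: 28 3-methylbut-2-enal; 29 allenylboronic acid pinacol ester
Product: 30 (4S)-6-methylhept-5-en-1-yn-4-ol
Conditions: (S)-3,3′-bis(2,4,6-triisopropylphenyl)-1,1′-binaphthyl-2,2′-diyl hydrogen phosphate (10 mol %), 4 Å molecular sieves, toluene, 0 °C
Reagents that add atoms: none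
Why: Brønsted-acid-catalysed asymmetric propargylation (SE2′ addition of the allenylboronate through a six-membered transition state organised by the chiral phosphoric acid) attacks the Si face of the aldehyde and sets the (S) carbinol.

Step 20
Reactants: 30 homopropargylic alcohol
Product: 31 tert-butyldimethylsilyl ether of 30
Conditions: t-BuMe2SiCl, imidazole, DMF, 25 °C
Reagents that add atoms: tert-butyldimethylsilyl chloride, CC(C)(C)[Si](C)(C)Cl
Why: Silylation keeps the ionisable allylic alkoxide away from the Lewis-acidic aluminium and zirconium reagents of the next steps.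

Step 21
Reactants: 31 silyl ether
Product: 33 (E)-alkenyl iodide, via alkenylalane 32 (not isolated)
Conditions: Me3Al, Cp2ZrCl2 (zirconocene dichloride, cat.), CH2Cl2, 0 → 25 °C; then I2, THF, −30 °C
Reagents that add atoms: trimethylaluminium, C[Al](C)C; iodine, II
Why: Zirconium-catalysed carboalumination adds methyl and aluminium syn across the terminal alkyne with methyl on the internal carbon, and iodinolysis with retention gives the E trisubstituted alkenyl iodide.

Step 22
Reactants: 33 alkenyl iodide; 34 (4-bromobut-1-yn-1-yl)trimethylsilane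
Product: 37 terminal enyne silyl ether, via alkylzinc bromide 35 (not isolated), via silylalkyne 36 (not isolated)
Conditions: 34, Zn dust, I2 (cat.), N,N-dimethylacetamide, 70 °C; then 33, PdCl2(dppf) (cat.; dppf = 1,1′-bis(diphenylphosphino)ferrocene), THF, 40 °C; then K2CO3, MeOH, 25 °C
Reagents that add atoms: none
Why: Negishi coupling of the alkylzinc bromide with the alkenyl iodide retains the E geometry, and methanolysis then removes the alkynyl silyl group while the silyl ether stays.

Step 23
Reactants: 37 terminal enyne
Product: 39 (E,E)-dienyl iodide silyl ether, via alkenylalane 38 (not isolated)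
Conditions: Me3Al, Cp2ZrCl2 (cat.), CH2Cl2, 0 → 25 °C; then I2, THF, −30 °C
Reagents that add atoms: trimethylaluminium, C[Al](C)C; iodine, II
Why: A second zirconium-catalysed carboalumination with iodinolysis installs the terminal E alkenyl iodide by syn addition and retention, and the trisubstituted alkenes are inert.

Step 24
Reactants: 39 silyl ether
Product: 40 (4S,6E,10E)-11-iodo-2,6,10-trimethylundeca-2,6,10-trien-4-ol
Conditions: Bu4NF, THF, 0 → 25 °C
Reagents that add atoms: none
Why: Fluoride desilylation frees the allylic alcohol needed to direct the epoxidation.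

Step 25
Reactants: 40 allylic alcohol
Product: 41 threo epoxy alcohol (carbinol S, oxirane carbon R)
Conditions: Ti(OiPr)4 (cat.), t-BuOOH, 4 Å molecular sieves, CH2Cl2, −20 °C
Reagents that add atoms: tert-butyl hydroperoxide, CC(C)(C)OO
Why: Hydroxyl-directed titanium-catalysed epoxidation reaches only the allylic alkene, and A(1,3) strain from the cis methyl holds the carbinol C–H in the alkene plane so that oxygen is delivered syn to the hydroxyl, giving the threo epoxide.

Step 26
Reactants: 27 vinyl bis-silyl ether; 41 epoxy alkenyl iodide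
Product: 43 coupled bis-silyl ether, via alkylborane 42 (not isolated)
Conditions: 9-BBN, THF, 25 → 50 °C; then aq. Cs2CO3, 41, PdCl2(dppf) (cat.), AsPh3, DMF, 25 °C
Reagents that add atoms: none
Why: B-alkyl Suzuki–Miyaura coupling: 9-BBN hydroborates only the terminal vinyl group (the tetrasubstituted alkene is inert), and the primary alkylborane couples with the alkenyl iodide with retention of the E geometry and tolerance of epoxide and free hydroxyls.

Step 27
Reactants: 43 coupled bis-silyl ether
Product: 44 allylic alcohol tetraol
Conditions: Bu4NF, THF, 0 → 25 °C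
Reagents that add atoms: none
Why: Fluoride removes the two primary silyl ethers at or below room temperature, conditions under which the trisubstituted epoxide and the alkenes should persist.

Step 28
Reactants: 44 allylic alcohol tetraol
Product: 45 CNP0161066.1
Conditions: MnO2 (activated), CH2Cl2, 25 °C
Reagents that add atoms: none
Why: Manganese dioxide oxidises only the allylic primary alcohol to the enal, with retention of the Z geometry, and leaves the saturated primary, secondary and tertiary alcohols and the epoxide untouched.

Compound list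
1 | (S)-(+)-carvone | CC1=CC[C@@H](CC1=O)C(C)=C | starting material
2 | (1S,4S,6S)-1-methyl-4-(prop-1-en-2-yl)-7-oxabicyclo[4.1.0]heptan-2-one (epoxide oxygen trans to isopropenyl) | [C@H]1(C(C)=C)C[C@@H]2O[C@]2(C)C(=O)C1 | intermediate
3 | (1S,4S)-1-methyl-4-(prop-1-en-2-yl)cyclohexane-1,2-diol (tertiary OH trans to isopropenyl; C2 carbinol as epimer mixture) | [C@H]1(C(C)=C)CC[C@](C)(O)C(O)C1 | intermediate
4 | (2S,5S)-2-hydroxy-2-methyl-5-(prop-1-en-2-yl)cyclohexan-1-one | [C@H]1(C(C)=C)CC[C@](C)(O)C(=O)C1 | intermediate
5 | (2S,5S)-2-methyl-5-(prop-1-en-2-yl)-2-(triethylsilyloxy)cyclohexan-1-one | [C@H]1(C(C)=C)CC[C@](C)(O[Si](CC)(CC)CC)C(=O)C1 | intermediate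
6 | allyl bromide | C=CCBr | starting material
7 | lithium enolate of 5 (enolate toward C6) | [C@H]1(C(C)=C)CC[C@](C)(O[Si](CC)(CC)CC)C(O[Li])=C1 | intermediate
8 | (2S,5S,6R)-6-allyl-2-methyl-5-(prop-1-en-2-yl)-2-(triethylsilyloxy)cyclohexan-1-one (allyl trans to isopropenyl) | [C@H]1(C(C)=C)CC[C@](C)(O[Si](CC)(CC)CC)C(=O)[C@@H]1CC=C | intermediate
9 | (methoxymethyl)triphenylphosphonium chloride | COC[P+](c1ccccc1)(c1ccccc1)c1ccccc1.[Cl-] | starting material
10 | triethylsilyl ether of 11 ((E)-methoxymethylene at C5) | [C@H]1(C(C)=C)CC[C@](C)(O[Si](CC)(CC)CC)/C(=C/OC)[C@@H]1CC=C | intermediate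
11 | (1S,3R,4S)-3-allyl-2-[(E)-methoxymethylidene]-1-methyl-4-(prop-1-en-2-yl)cyclohexan-1-ol (key-step precursor) | [C@H]1(C(C)=C)CC[C@](C)(O)/C(=C/OC)[C@@H]1CC=C | intermediate
12 | ethylzinc alkoxide of 11 | [C@H]1(C(C)=C)CC[C@](C)(O[Zn]CC)/C(=C/OC)[C@@H]1CC=C | intermediate
13 | 8-allyl-1-methoxy-4-methyl-7-(prop-1-en-2-yl)spiro[2.5]octan-4-ol, cyclopropane CH2 cis to the hydroxyl, methoxy carbon trans (key-step product) | [C@H]1(C(C)=C)CC[C@](C)(O)[C@@](C2)([C@H]2OC)[C@@H]1CC=C | intermediate
14 | bis(3-methylbutan-2-yl)(alkyl)borane from hydroboration of the allyl group of 13 | [C@H]1(C(C)=C)CC[C@](C)(O)[C@@](C2)([C@H]2OC)[C@@H]1CCCB(C(C)C(C)C)C(C)C(C)C | intermediate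
15 | diol: 13 with the allyl group converted into a 3-hydroxypropyl arm | [C@H]1(C(C)=C)CC[C@](C)(O)[C@@](C2)([C@H]2OC)[C@@H]1CCCO | intermediate
16 | bis(tert-butyldimethylsilyl) ether of 15 (C4 oxygen and primary oxygen) | [C@H]1(C(C)=C)CC[C@](C)(O[Si](C)(C)C(C)(C)C)[C@@](C2)([C@H]2OC)[C@@H]1CCCO[Si](C)(C)C(C)(C)C | intermediate
17 | ozonide (1,2,4-trioxolane) of the isopropenyl group of 16 | [C@H]1(C3(C)OCOO3)CC[C@](C)(O[Si](C)(C)C(C)(C)C)[C@@](C2)([C@H]2OC)[C@@H]1CCCO[Si](C)(C)C(C)(C)C | intermediate
18 | C1 methyl ketone (acetyl in place of isopropenyl) | [C@H]1(C(C)=O)CC[C@](C)(O[Si](C)(C)C(C)(C)C)[C@@](C2)([C@H]2OC)[C@@H]1CCCO[Si](C)(C)C(C)(C)C | intermediate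
19 | (Z)-trimethylsilyl enol ether of 18 (exocyclic C1=C, silyloxy cis to C6) | C/C(O[Si](C)(C)C)=C1\CC[C@](C)(O[Si](C)(C)C(C)(C)C)[C@@](C2)([C@H]2OC)[C@@H]1CCCO[Si](C)(C)C(C)(C)C | intermediate
20 | (Z)-lithium enolate corresponding to 19 | C/C(O[Li])=C1\CC[C@](C)(O[Si](C)(C)C(C)(C)C)[C@@](C2)([C@H]2OC)[C@@H]1CCCO[Si](C)(C)C(C)(C)C | intermediate
21 | (Z)-enol triflate (triflyloxy cis to C6) | C/C(OS(=O)(=O)C(F)(F)F)=C1\CC[C@](C)(O[Si](C)(C)C(C)(C)C)[C@@](C2)([C@H]2OC)[C@@H]1CCCO[Si](C)(C)C(C)(C)C | intermediate
22 | methyl (Z)-2-(cyclohexylidene)propanoate (ester cis to C6), cyclopropane and both silyl ethers intact | C/C(C(=O)OC)=C1\CC[C@](C)(O[Si](C)(C)C(C)(C)C)[C@@](C2)([C@H]2OC)[C@@H]1CCCO[Si](C)(C)C(C)(C)C | intermediate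
23 | C5 aldehyde: C5 bears CH3 (cis to the C4 silyloxy group) and CHO; 3-hydroxypropyl at C6; (Z)-enoate at C1 | C/C(C(=O)OC)=C1\CC[C@](C)(O[Si](C)(C)C(C)(C)C)[C@@](C)(C=O)[C@@H]1CCCO | intermediate
24 | C5 vinyl analogue of 23 | C/C(C(=O)OC)=C1\CC[C@](C)(O[Si](C)(C)C(C)(C)C)[C@@](C)(C=C)[C@@H]1CCCO | intermediate
25 | (Z)-allylic alcohol from reduction of the ester of 24 | C/C(CO)=C1\CC[C@](C)(O[Si](C)(C)C(C)(C)C)[C@@](C)(C=C)[C@@H]1CCCO | intermediate
26 | triol: 25 with the C4 hydroxyl free | C/C(CO)=C1\CC[C@](C)(O)[C@@](C)(C=C)[C@@H]1CCCO | intermediate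
27 | bis(tert-butyldimethylsilyl) ether of 26 at the allylic and the primary oxygen, C4 hydroxyl free | C/C(CO[Si](C)(C)C(C)(C)C)=C1\CC[C@](C)(O)[C@@](C)(C=C)[C@@H]1CCCO[Si](C)(C)C(C)(C)C | intermediate
28 | 3-methylbut-2-enal | CC(C)=CC=O | starting material
29 | allenylboronic acid pinacol ester | C=C=CB1OC(C)(C)C(C)(C)O1 | starting material
30 | (4S)-6-methylhept-5-en-1-yn-4-ol | C#CC[C@H](O)C=C(C)C | intermediate
31 | tert-butyldimethylsilyl ether of 30 | C#CC[C@H](O[Si](C)(C)C(C)(C)C)C=C(C)C | intermediate
32 | (E)-alkenyl(dimethyl)alane from methylalumination of 31 | C[Al](C)/C=C(\C)C[C@H](O[Si](C)(C)C(C)(C)C)C=C(C)C | intermediate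
33 | tert-butyldimethylsilyl ether of (1E,4S)-1-iodo-2,6-dimethylhepta-1,5-dien-4-ol | I/C=C(\C)C[C@H](O[Si](C)(C)C(C)(C)C)C=C(C)C | intermediate
34 | (4-bromobut-1-yn-1-yl)trimethylsilane | C[Si](C)(C)C#CCCBr | starting material
35 | [4-(trimethylsilyl)but-3-yn-1-yl]zinc bromide | C[Si](C)(C)C#CCC[Zn]Br | intermediate
36 | C-trimethylsilyl derivative of 37 | C[Si](C)(C)C#CCC/C=C(\C)C[C@H](O[Si](C)(C)C(C)(C)C)C=C(C)C | intermediate
37 | tert-butyldimethylsilyl ether of (5E,8S)-6,10-dimethylundeca-5,9-dien-1-yn-8-ol | C#CCC/C=C(\C)C[C@H](O[Si](C)(C)C(C)(C)C)C=C(C)C | intermediate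
38 | (E)-alkenyl(dimethyl)alane from methylalumination of 37 | C[Al](C)/C=C(\C)CC/C=C(\C)C[C@H](O[Si](C)(C)C(C)(C)C)C=C(C)C | intermediate
39 | tert-butyldimethylsilyl ether of 40 | I/C=C(\C)CC/C=C(\C)C[C@H](O[Si](C)(C)C(C)(C)C)C=C(C)C | intermediate
40 | (4S,6E,10E)-11-iodo-2,6,10-trimethylundeca-2,6,10-trien-4-ol | I/C=C(\C)CC/C=C(\C)C[C@H](O)C=C(C)C | intermediate
41 | (1S,3E,7E)-1-[(2R)-3,3-dimethyloxiran-2-yl]-8-iodo-3,7-dimethylocta-3,7-dien-1-ol | I/C=C(\C)CC/C=C(\C)C[C@H](O)[C@H]1OC1(C)C | intermediate
42 | B-alkyl-9-borabicyclo[3.3.1]nonane from hydroboration of the vinyl group of 27 | C/C(CO[Si](C)(C)C(C)(C)C)=C1\CC[C@](C)(O)[C@@](C)(CCB2C3CCCC2CCC3)[C@@H]1CCCO[Si](C)(C)C(C)(C)C | intermediate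
43 | coupled product: target skeleton with the allylic and the primary oxygen silylated and CH2OSi in place of CHO | C/C(CO[Si](C)(C)C(C)(C)C)=C1\CC[C@](C)(O)[C@@](C)(CC/C=C(\C)CC/C=C(\C)C[C@H](O)[C@H]2OC2(C)C)[C@@H]1CCCO[Si](C)(C)C(C)(C)C | intermediate
44 | allylic alcohol corresponding to the target (CH2OH in place of CHO) | C/C(CO)=C1\CC[C@](C)(O)[C@@](C)(CC/C=C(\C)CC/C=C(\C)C[C@H](O)[C@H]2OC2(C)C)[C@@H]1CCCO | intermediate
45 | CNP0161066.1 | C/C(C=O)=C1\CC[C@](C)(O)[C@@](C)(CC/C=C(\C)CC/C=C(\C)C[C@H](O)[C@H]2OC2(C)C)[C@@H]1CCCO | target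

Total step count: 28 (steps 1–18 and 26–28 on the ring line, steps 19–25 on the side-chain line). Longest linear sequence: 21 steps (1–18, then 26–28) from (S)-carvone.

Steps most likely to fail:

Step 7. Methylene transfer may be diverted to the allyl or isopropenyl alkenes, or the zinc halide medium may unravel the acid-labile hydroxy methoxycyclopropane. The fallback abandons the zinc carbenoid for a samarium carbenoid (samarium amalgam from Sm and HgCl2, ClCH2I, THF, −78 → 25 °C). This reagent cyclopropanates only alkenes held next to a samarium alkoxide and generates no strong Lewis acid, so the change lies in the metal carbenoid and its mode of substrate binding, not in the conditions of the zinc reaction. It sets out from 11 and comes back at 13, with no compound outside the list (F0).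

Step 11. Enolisation may run toward the methyl group, or may give the enol ether with oxygen cis to C2; either would end in a wrong regio- or geometric isomer of the enal. The fallback sets out from 18 and builds the enolate by addition to a ketene. Haloform cleavage (NaOBr, dioxane–water, 0 °C) gives the C1 carboxylic acid F1. 1-Chloro-N,N,2-trimethylprop-1-en-1-amine converts it under neutral conditions into the acid chloride F2. Et3N in toluene dehydrochlorinates this to the disubstituted ketene F3. MeLi at −78 °C adds in the plane of the ketene substituents from the side of the unbranched C2, which places the oxygen cis to C6. The route is rejoined at lithium enolate 20, which is triflated to 21 as in step 12.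

Step 14. Ionisation at the silyloxy-bearing C4, assisted by the donor cyclopropane, or premature loss of the tertiary silyl group, would fragment the ring system to a β,γ-unsaturated aldehyde. The fallback sets out from 22 and replaces the proton by a soft metal electrophile. Hg(OAc)2 in MeOH opens the cyclopropane at its CH2 carbon to the acetoxymercurio dimethyl acetal F4. NaBH4 in aqueous NaOH removes the mercury to give the C5-methyl dimethyl acetal F5. Aqueous acetic acid in THF (40 °C), harmless once the cyclopropane is gone, hydrolyses the acetal and the primary silyl ether, and the route is rejoined at 23.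

Further compounds
F0 | step 7 | none | none
F1 | step 11 | C1 carboxylic acid (CO2H in place of the acetyl group of 18) | [C@H]1(C(O)=O)CC[C@](C)(O[Si](C)(C)C(C)(C)C)[C@@](C2)([C@H]2OC)[C@@H]1CCCO[Si](C)(C)C(C)(C)C
F2 | step 11 | acid chloride of F1 | [C@H]1(C(Cl)=O)CC[C@](C)(O[Si](C)(C)C(C)(C)C)[C@@](C2)([C@H]2OC)[C@@H]1CCCO[Si](C)(C)C(C)(C)C
F3 | step 11 | ketene with the C=C=O unit exocyclic at C1 | O=C=C1CC[C@](C)(O[Si](C)(C)C(C)(C)C)[C@@](C2)([C@H]2OC)[C@@H]1CCCO[Si](C)(C)C(C)(C)C
F4 | step 14 | acetoxymercurio dimethyl acetal (C5 bears CH2HgOAc and CH(OMe)2) | C/C(C(=O)OC)=C1\CC[C@](C)(O[Si](C)(C)C(C)(C)C)[C@@](C[Hg]OC(C)=O)(C(OC)OC)[C@@H]1CCCO[Si](C)(C)C(C)(C)C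
F5 | step 14 | C5-methyl dimethyl acetal (C5 bears CH3 and CH(OMe)2) | C/C(C(=O)OC)=C1\CC[C@](C)(O[Si](C)(C)C(C)(C)C)[C@@](C)(C(OC)OC)[C@@H]1CCCO[Si](C)(C)C(C)(C)C
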